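The data stem from a simulated flask for an exercise; the scatter is artificial.

Count the partner before reading any curve. Every proposed step takes partner, so free partner is the concentration common to their rates. One partner per substrate gives a mono adduct of either kind, and bis adduct needs a second.

| setting | zeta | theta | eta | grey | amber | violet |
|---|---|---|---|---|---|---|
| substrate | 20 mM | 20 mM | 20 mM | 20 mM | 20 mM | 20 mM |
| partner | 25 mM | 36 mM | 68 mM | 24.0 mM | 40.0 mM | 60.0 mM |
| remark | run made earlier | run made earlier | run made earlier |  |  |  |
| time |  |  |  | 8.0 min | 8.0 min | 8.0 min |

- zeta (time / min: bis adduct / %, mono adduct / %): 1.50: 15, 28; 3.00: 21, 28; 5.00: 26, 31; 6.00: 26, 34; 8.00: 29, 32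
- theta (time / min: bis adduct / %, mono adduct / %): 0.667: 15, 28; 2.00: 36, 35; 4.00: 46, 32; 6.00: 53, 34; 8.00: 58, 32
- eta (time / min: bis adduct / %, mono adduct / %): 0.667: 29, 32; 1.33: 50, 36; 2.50: 66, 32; 4.00: 69, 32; 8.00: 76, 27

(readings scatter by 2 percentage points)

- final bis adduct, as a percentage of the substrate charged, for each flask in turn (grey, amber, violet)

- what may be going on: substrate + partner -> mono adduct; substrate + partner -> other mono adduct; partner + mono adduct -> bis adduct; partner + other mono adduct -> bis adduct

I called the partner beyond one per substrate, as a share of the substrate charged, the surplus s, with cA and cB the charges of substrate and partner: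

s = (cB − cA)/cA = 20.0% for grey

My first estimate for grey was bis adduct equal to s. But zeta, with s of 25.0%, read 29% at 8.00 min, which was more by 4 percentage points, with a scatter of 2 points. Unreacted substrate could account for such a gap. The balance of partner showed how:

bis adduct = s + substrate left − (cB/cA) × partner left

Here substrate left is a share of the substrate charged, and partner left a share of its own charge. Adding zeta's gap, I took 24.0% for grey.

Had grey stopped by then? Zeta rose 3 points from 6.00 min to 8.00 min, about the scatter, so I let that stand.

But theta read 58%, less than its s of 80.0%, so I did not use s as the estimate for amber or violet. For those I read a straight line between theta and eta: 60.2% for amber and 71.5% for violet.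

The forecast gave 25%, 63% and 73%, on this ground: “Bis adduct is therefore limited by the partner left after the first addition”. My amber stood lower by 2.8 points.

The flasks gave 24.5%, 61.9% and 71.5%.

    substrate + partner → mono adduct (k = 0.650 /M/s)
    substrate + partner → other mono adduct (k = 1.20 /M/s)
    partner + mono adduct → bis adduct (k = 0.0160 /M/s)
    partner + other mono adduct → bis adduct (k = 0.480 /M/s)

In grey, partner was the limiting reagent, with 1.3% of its charge left, and the balance gave 24.5%. In amber, s was 100%, and with 0% of the substrate and 19% of the partner left the balance gave 61.9%. At amber's charged concentrations, the half-life of other mono adduct by its passing into bis adduct was 0.60 min, and that of mono adduct was far longer, at 18 min. At 8.00 min, amber held 32.4% mono adduct and 5.77% other mono adduct.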